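The route rests on disconnecting the aryl ether bond O1–C7a of the dihydrofuran ring. In the key step the C2 alkoxide of an open-chain precursor attacks C7a and expels fluoride (intramolecular SNAr), closing the five-membered ring with both stereocentres already in place. The step exploits the position of C5 of the benzo ring (ring B), the carbon that carries the propenal chain, para to C7a: held as a formyl group, it stabilises the Meisenheimer complex and is then extended to the enal. The precursor is a 4-fluoro-3-methoxybenzaldehyde that bears, next to fluorine, a syn (1R,2S)-1-aryl-1,3-diol chain (primary oxygen silylated) made by an Evans syn aldol reaction.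

Key step: step 8

Remark: the SMILES is read as the trans (2R,3S) isomer; benzofuran numbering is used throughout, ring A being the 3,4-dimethoxyphenyl group and ring B the benzo ring.

Step 1
Reactants: 1 4-fluoro-3-methoxybenzaldehyde
Product: 2 2-(4-fluoro-3-methoxyphenyl)-1,3-dioxolane
Conditions: ethylene glycol, p-TsOH·H2O (cat.), toluene, reflux, Dean–Stark
Reagents that add atoms: ethylene glycol, OCCO
Why: Acid-catalysed acetalisation with azeotropic removal of water masks the formyl group as a dioxolane that should withstand the organometallic and enolate steps.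

Step 2
Reactants: 2 2-(4-fluoro-3-methoxyphenyl)-1,3-dioxolane
Product: 5 2-[5-(1,3-dioxolan-2-yl)-2-fluoro-3-methoxyphenyl]ethan-1-ol, via aryllithium 3 (not isolated), via arylmagnesium bromide 4 (not isolated)
Conditions: n-BuLi, PMDTA, THF, −78 °C; MgBr2·OEt2, −78 °C; oxirane, CuI (10 mol %), −78 to 0 °C; H2O work-up
Reagents that add atoms: oxirane, C1CO1
Why: Directed ortho-metalation, in which fluorine is the strongest acidifying substituent so that PMDTA-activated n-BuLi should remove the proton next to it (2-fluoroanisoles lithiate beside fluorine), followed by transmetalation to magnesium to suppress loss of LiF to an aryne and CuI-catalysed epoxide ring opening by the Grignard reagent.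

Step 3
Reactants: 5 2-[5-(1,3-dioxolan-2-yl)-2-fluoro-3-methoxyphenyl]ethan-1-ol
Product: 6 2-[5-(1,3-dioxolan-2-yl)-2-fluoro-3-methoxyphenyl]acetic acid
Conditions: TEMPO (cat.), NaOCl (cat.), NaClO2, MeCN–phosphate buffer (pH 6.7), 35 °C
Reagents that add atoms: sodium chlorite, [Na+].[O-]Cl=O
Why: TEMPO-catalysed oxidation with chlorite as terminal oxidant should take the primary alcohol through the aldehyde to the acid at near-neutral pH, which spares the dioxolane and the arene.

Step 4
Reactants: 6 2-[5-(1,3-dioxolan-2-yl)-2-fluoro-3-methoxyphenyl]acetic acid; 7 (4R)-4-benzyl-1,3-oxazolidin-2-one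
Product: 9 (4R)-4-benzyl-3-{2-[5-(1,3-dioxolan-2-yl)-2-fluoro-3-methoxyphenyl]acetyl}-1,3-oxazolidin-2-one, via mixed pivalic anhydride 8 (not isolated)
Conditions: PivCl, Et3N, THF, −20 °C; then 7, LiCl, −20 °C to rt
Reagents that add atoms: none
Why: N-Acylation of the oxazolidinone through the mixed pivalic anhydride (LiCl/Et3N activation) attaches the Evans auxiliary without a strong base.

Step 5
Reactants: 9 (4R)-4-benzyl-3-{2-[5-(1,3-dioxolan-2-yl)-2-fluoro-3-methoxyphenyl]acetyl}-1,3-oxazolidin-2-one; 10 3,4-dimethoxybenzaldehyde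
Product: 13 (4R)-4-benzyl-3-[(2R,3R)-3-(3,4-dimethoxyphenyl)-2-[5-(1,3-dioxolan-2-yl)-2-fluoro-3-methoxyphenyl]-3-hydroxypropanoyl]-1,3-oxazolidin-2-one, via dibutylboron enolate 11 (not isolated), via dibutylboron aldolate 12 (not isolated)
Conditions: Bu2BOTf, i-Pr2NEt, CH2Cl2, 0 °C; 10, −78 to 0 °C; pH 7 buffer, MeOH, 30% H2O2, 0 °C
Reagents that add atoms: none
Why: Evans syn aldol reaction, in which soft enolisation gives the Z boron enolate that adds to the aldehyde through a chair (Zimmerman–Traxler) transition state on the enolate face away from the benzyl group of the dipole-opposed auxiliary, so that both stereocentres should be set as (2R,3R) syn.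

Step 6
Reactants: 13 (4R)-4-benzyl-3-[(2R,3R)-3-(3,4-dimethoxyphenyl)-2-[5-(1,3-dioxolan-2-yl)-2-fluoro-3-methoxyphenyl]-3-hydroxypropanoyl]-1,3-oxazolidin-2-one
Product: 15 3-[(1R,2S)-1-(3,4-dimethoxyphenyl)-1,3-dihydroxypropan-2-yl]-4-fluoro-5-methoxybenzaldehyde, via diol acetal 14 (not isolated)
Conditions: LiBH4, MeOH (1 equiv), THF, 0 °C; then 0.5 M aq. HCl–THF, rt
Reagents that add atoms: water, O
Why: Reductive cleavage of the auxiliary by hydride attack on the exocyclic imide carbonyl should give the primary alcohol without touching either stereocentre (the descriptor at the former α-carbon changes from R to S only through the priority change), and the dilute-acid work-up hydrolyses the dioxolane (acetal hydrolysis) much faster than the benzylic carbinol can ionise.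

Step 7
Reactants: 15 3-[(1R,2S)-1-(3,4-dimethoxyphenyl)-1,3-dihydroxypropan-2-yl]-4-fluoro-5-methoxybenzaldehyde
Product: 16 3-[(1R,2S)-1-(3,4-dimethoxyphenyl)-1-hydroxy-3-[(triisopropylsilyl)oxy]propan-2-yl]-4-fluoro-5-methoxybenzaldehyde
Conditions: TIPSCl, imidazole, DMF, 0 °C
Reagents that add atoms: triisopropylsilyl chloride, CC(C)[Si](Cl)(C(C)C)C(C)C
Why: Silyl ether formation is sterically controlled, so the bulky chlorosilane should react with the primary hydroxyl and leave the hindered secondary benzylic one free.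

Step 8
Reactants: 16 3-[(1R,2S)-1-(3,4-dimethoxyphenyl)-1-hydroxy-3-[(triisopropylsilyl)oxy]propan-2-yl]-4-fluoro-5-methoxybenzaldehyde
Product: 18 (2R,3S)-2-(3,4-dimethoxyphenyl)-7-methoxy-3-{[(triisopropylsilyl)oxy]methyl}-2,3-dihydro-1-benzofuran-5-carbaldehyde, via sodium alkoxide 17 (not isolated)
Conditions: NaH (1.2 equiv), THF–DMF (4:1), 0 °C to rt
Reagents that add atoms: none
Why: NaH deprotonates the only free hydroxyl and the C2 alkoxide adds to C7a, which carries fluorine and stands para to the formyl group at C5, to give a Meisenheimer complex whose charge is delocalised onto the formyl oxygen; loss of fluoride restores the arene (addition–elimination SNAr). The closest known reaction type is the displacement of fluoride from 4-fluorobenzaldehydes by alkoxides, here run intramolecularly. The dihydrofuran ring (O1, C2, C3, C3a, C7a) is closed in the 5-exo-trig mode, the C7a–C7 bond that takes up the electrons lying outside the new ring. No stereocentre is formed: C2 and C3 keep the configuration set in the aldol step because no bond at either centre is made or broken, and the syn (1R,2S) chain becomes the trans (2R,3S) ring. The step needs O-selectivity, secured by the triisopropylsilyl ether on the primary oxygen (too bulky to migrate readily to the alkoxide), and site selectivity, secured by the single C–F bond; C3–H is not acidified because C3a is meta to the formyl group, so the base should not epimerise C3.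

Step 9
Reactants: 18 (2R,3S)-2-(3,4-dimethoxyphenyl)-7-methoxy-3-{[(triisopropylsilyl)oxy]methyl}-2,3-dihydro-1-benzofuran-5-carbaldehyde; 19 (triphenylphosphoranylidene)acetaldehyde
Product: 20 (2E)-3-[(2R,3S)-2-(3,4-dimethoxyphenyl)-7-methoxy-3-{[(triisopropylsilyl)oxy]methyl}-2,3-dihydro-1-benzofuran-5-yl]prop-2-enal
Conditions: 19 (1.3 equiv), toluene, 80 °C
Reagents that add atoms: none
Why: Wittig olefination with a carbonyl-stabilised ylide should give the E enal, the formyl group that activated the ring closure now serving as the anchor of the side chain.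

Step 10
Reactants: 20 (2E)-3-[(2R,3S)-2-(3,4-dimethoxyphenyl)-7-methoxy-3-{[(triisopropylsilyl)oxy]methyl}-2,3-dihydro-1-benzofuran-5-yl]prop-2-enal
Product: 21 (2E)-3-[(2R,3S)-2-(3,4-dimethoxyphenyl)-3-(hydroxymethyl)-7-methoxy-2,3-dihydro-1-benzofuran-5-yl]prop-2-enal (4-O-methylbalanophonin)
Conditions: Bu4NF, AcOH, THF, 0 °C to rt
Reagents that add atoms: none
Why: Fluoride-mediated cleavage of the silyl ether, buffered with acetic acid, should free the primary alcohol without base-induced change at the enal or at C2 and C3.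

Compound list

1 | 4-fluoro-3-methoxybenzaldehyde | COc1cc(C=O)ccc1F | starting material
2 | 2-(4-fluoro-3-methoxyphenyl)-1,3-dioxolane | COc1cc(C2OCCO2)ccc1F | intermediate
3 | [5-(1,3-dioxolan-2-yl)-2-fluoro-3-methoxyphenyl]lithium | [Li]c1cc(C2OCCO2)cc(OC)c1F | intermediate
4 | [5-(1,3-dioxolan-2-yl)-2-fluoro-3-methoxyphenyl]magnesium bromide | Br[Mg]c1cc(C2OCCO2)cc(OC)c1F | intermediate
5 | 2-[5-(1,3-dioxolan-2-yl)-2-fluoro-3-methoxyphenyl]ethan-1-ol | OCCc1cc(C2OCCO2)cc(OC)c1F | intermediate
6 | 2-[5-(1,3-dioxolan-2-yl)-2-fluoro-3-methoxyphenyl]acetic acid | OC(=O)Cc1cc(C2OCCO2)cc(OC)c1F | intermediate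
7 | (4R)-4-benzyl-1,3-oxazolidin-2-one | O=C1N[C@H](Cc2ccccc2)CO1 | starting material
8 | 2-[5-(1,3-dioxolan-2-yl)-2-fluoro-3-methoxyphenyl]acetic pivalic anhydride | CC(C)(C)C(=O)OC(=O)Cc1cc(C2OCCO2)cc(OC)c1F | intermediate
9 | (4R)-4-benzyl-3-{2-[5-(1,3-dioxolan-2-yl)-2-fluoro-3-methoxyphenyl]acetyl}-1,3-oxazolidin-2-one | O=C1OC[C@@H](Cc2ccccc2)N1C(=O)Cc1cc(C2OCCO2)cc(OC)c1F | intermediate
10 | 3,4-dimethoxybenzaldehyde | COc1ccc(C=O)cc1OC | starting material
11 | (Z)-dibutylboron enolate of 9 | CCCCB(CCCC)O/C(=C\c1cc(C2OCCO2)cc(OC)c1F)N1[C@H](Cc2ccccc2)COC1=O | intermediate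
12 | dibutylboron aldolate of 13 (O-dibutylboryl derivative) | O=C1OC[C@@H](Cc2ccccc2)N1C(=O)[C@H](c2cc(C3OCCO3)cc(OC)c2F)[C@@H](OB(CCCC)CCCC)c2ccc(OC)c(OC)c2 | intermediate
13 | (4R)-4-benzyl-3-[(2R,3R)-3-(3,4-dimethoxyphenyl)-2-[5-(1,3-dioxolan-2-yl)-2-fluoro-3-methoxyphenyl]-3-hydroxypropanoyl]-1,3-oxazolidin-2-one | O=C1OC[C@@H](Cc2ccccc2)N1C(=O)[C@H](c2cc(C3OCCO3)cc(OC)c2F)[C@@H](O)c2ccc(OC)c(OC)c2 | intermediate
14 | (1R,2S)-1-(3,4-dimethoxyphenyl)-2-[5-(1,3-dioxolan-2-yl)-2-fluoro-3-methoxyphenyl]propane-1,3-diol | COc1ccc([C@H](O)[C@H](CO)c2cc(C3OCCO3)cc(OC)c2F)cc1OC | intermediate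
15 | 3-[(1R,2S)-1-(3,4-dimethoxyphenyl)-1,3-dihydroxypropan-2-yl]-4-fluoro-5-methoxybenzaldehyde | COc1ccc([C@H](O)[C@H](CO)c2cc(C=O)cc(OC)c2F)cc1OC | intermediate
16 | 3-[(1R,2S)-1-(3,4-dimethoxyphenyl)-1-hydroxy-3-[(triisopropylsilyl)oxy]propan-2-yl]-4-fluoro-5-methoxybenzaldehyde | COc1ccc([C@H](O)[C@H](CO[Si](C(C)C)(C(C)C)C(C)C)c2cc(C=O)cc(OC)c2F)cc1OC | intermediate
17 | sodium alkoxide of 16 | COc1ccc([C@H]([O-])[C@H](CO[Si](C(C)C)(C(C)C)C(C)C)c2cc(C=O)cc(OC)c2F)cc1OC.[Na+] | intermediate
18 | (2R,3S)-2-(3,4-dimethoxyphenyl)-7-methoxy-3-{[(triisopropylsilyl)oxy]methyl}-2,3-dihydro-1-benzofuran-5-carbaldehyde | COc1ccc([C@@H]2Oc3c(OC)cc(C=O)cc3[C@H]2CO[Si](C(C)C)(C(C)C)C(C)C)cc1OC | intermediate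
19 | (triphenylphosphoranylidene)acetaldehyde | O=CC=P(c1ccccc1)(c1ccccc1)c1ccccc1 | starting material
20 | (2E)-3-[(2R,3S)-2-(3,4-dimethoxyphenyl)-7-methoxy-3-{[(triisopropylsilyl)oxy]methyl}-2,3-dihydro-1-benzofuran-5-yl]prop-2-enal | COc1ccc([C@@H]2Oc3c(OC)cc(/C=C/C=O)cc3[C@H]2CO[Si](C(C)C)(C(C)C)C(C)C)cc1OC | intermediate
21 | (2E)-3-[(2R,3S)-2-(3,4-dimethoxyphenyl)-3-(hydroxymethyl)-7-methoxy-2,3-dihydro-1-benzofuran-5-yl]prop-2-enal (4-O-methylbalanophonin) | COc1ccc([C@@H]2Oc3c(OC)cc(/C=C/C=O)cc3[C@H]2CO)cc1OC | target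

Total step count: 10
Longest linear sequence: 10 steps (1 to 21)

Steps most likely to fail

Step 2. The metalation may take place between the methoxy and dioxolanyl groups instead of next to fluorine, or the ortho-fluoroaryl metal may lose metal fluoride to an aryne before it is trapped. Fallback, setting out from 2 and coming back at 6: iridium-catalysed C–H borylation of 2 ([Ir(OMe)(cod)]2, 4,4'-di-tert-butyl-2,2'-bipyridine, B2pin2, THF, 70 °C) is steered by sterics and by the small, activating fluorine to the C–H beside fluorine. It would give 2-[5-(1,3-dioxolan-2-yl)-2-fluoro-3-methoxyphenyl]-4,4,5,5-tetramethyl-1,3,2-dioxaborolane F1. Suzuki–Miyaura coupling of this boronic ester with ethyl bromoacetate (Pd(OAc)2, tri(1-naphthyl)phosphine, K3PO4, THF–H2O) would give ethyl 2-[5-(1,3-dioxolan-2-yl)-2-fluoro-3-methoxyphenyl]acetate F2. Saponification with LiOH in THF–H2O would then give acid 6.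

Step 8. The alkoxide or the base may add to the formyl group, with hydride transfer or condensation consuming the aldehyde faster than the strained 5-exo ipso attack. Silyl migration may also free the primary oxygen, which would then close the six-membered ether. Fallback, setting out from 16 and coming back at 18: the formyl group is exchanged for a nitrile, which activates C7a equally but cannot bind the alkoxide irreversibly. I2 and aqueous NH3 in THF would turn 16 into 3-[(1R,2S)-1-(3,4-dimethoxyphenyl)-1-hydroxy-3-[(triisopropylsilyl)oxy]propan-2-yl]-4-fluoro-5-methoxybenzonitrile F8. NaH in THF–DMF would close the ring to (2R,3S)-2-(3,4-dimethoxyphenyl)-7-methoxy-3-{[(triisopropylsilyl)oxy]methyl}-2,3-dihydro-1-benzofuran-5-carbonitrile F9. Partial reduction with i-Bu2AlH (toluene, −78 °C) and hydrolysis of the imine with dilute aqueous acid would give aldehyde 18.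

Step 5. Retro-aldol equilibration of the hindered α-aryl aldolate with the electron-rich aldehyde may erode facial and syn selectivity, or the boron triflate may open the dioxolane. Fallback, setting out from 6 and coming back at 15: the two stereocentres are set by a catalyst-controlled carbene C–H insertion instead of an auxiliary-controlled aldol reaction.
- Acid 6 is esterified (MeI, K2CO3, DMF) to methyl 2-[5-(1,3-dioxolan-2-yl)-2-fluoro-3-methoxyphenyl]acetate F3.
- Diazo transfer (4-acetamidobenzenesulfonyl azide, DBU, MeCN) gives methyl 2-diazo-2-[5-(1,3-dioxolan-2-yl)-2-fluoro-3-methoxyphenyl]acetate F4.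
- 3,4-Dimethoxybenzyl alcohol is silylated (TBSCl, imidazole) to tert-butyl[(3,4-dimethoxyphenyl)methoxy]dimethylsilane F5.
- Insertion of the rhodium carbene from the diazo ester into the benzylic C–H bond of this silyl ether would give the syn ester methyl (2R,3R)-3-[(tert-butyldimethylsilyl)oxy]-3-(3,4-dimethoxyphenyl)-2-[5-(1,3-dioxolan-2-yl)-2-fluoro-3-methoxyphenyl]propanoate F6. The catalyst is Rh2(S-DOSP)4 or its enantiomer Rh2(R-DOSP)4, whichever delivers the (2R,3R) isomer, in 2,2-dimethylbutane at rt.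
- HF·pyridine in THF removes the silyl group to give methyl (2R,3R)-3-(3,4-dimethoxyphenyl)-2-[5-(1,3-dioxolan-2-yl)-2-fluoro-3-methoxyphenyl]-3-hydroxypropanoate F7.
- LiBH4 in THF reduces the ester to diol acetal 14, and the dilute-acid work-up of step 6 gives 15.

Further compounds

F1 | step 2 | 2-[5-(1,3-dioxolan-2-yl)-2-fluoro-3-methoxyphenyl]-4,4,5,5-tetramethyl-1,3,2-dioxaborolane | COc1cc(C2OCCO2)cc(B3OC(C)(C)C(C)(C)O3)c1F
F2 | step 2 | ethyl 2-[5-(1,3-dioxolan-2-yl)-2-fluoro-3-methoxyphenyl]acetate | CCOC(=O)Cc1cc(C2OCCO2)cc(OC)c1F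
F3 | step 5 | methyl 2-[5-(1,3-dioxolan-2-yl)-2-fluoro-3-methoxyphenyl]acetate | COC(=O)Cc1cc(C2OCCO2)cc(OC)c1F
F4 | step 5 | methyl 2-diazo-2-[5-(1,3-dioxolan-2-yl)-2-fluoro-3-methoxyphenyl]acetate | COC(=O)C(=[N+]=[N-])c1cc(C2OCCO2)cc(OC)c1F
F5 | step 5 | tert-butyl[(3,4-dimethoxyphenyl)methoxy]dimethylsilane | COc1ccc(CO[Si](C)(C)C(C)(C)C)cc1OC
F6 | step 5 | methyl (2R,3R)-3-[(tert-butyldimethylsilyl)oxy]-3-(3,4-dimethoxyphenyl)-2-[5-(1,3-dioxolan-2-yl)-2-fluoro-3-methoxyphenyl]propanoate | COC(=O)[C@H](c1cc(C2OCCO2)cc(OC)c1F)[C@@H](O[Si](C)(C)C(C)(C)C)c1ccc(OC)c(OC)c1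
F7 | step 5 | methyl (2R,3R)-3-(3,4-dimethoxyphenyl)-2-[5-(1,3-dioxolan-2-yl)-2-fluoro-3-methoxyphenyl]-3-hydroxypropanoate | COC(=O)[C@H](c1cc(C2OCCO2)cc(OC)c1F)[C@@H](O)c1ccc(OC)c(OC)c1
F8 | step 8 | 3-[(1R,2S)-1-(3,4-dimethoxyphenyl)-1-hydroxy-3-[(triisopropylsilyl)oxy]propan-2-yl]-4-fluoro-5-methoxybenzonitrile | COc1ccc([C@H](O)[C@H](CO[Si](C(C)C)(C(C)C)C(C)C)c2cc(C#N)cc(OC)c2F)cc1OC
F9 | step 8 | (2R,3S)-2-(3,4-dimethoxyphenyl)-7-methoxy-3-{[(triisopropylsilyl)oxy]methyl}-2,3-dihydro-1-benzofuran-5-carbonitrile | COc1ccc([C@@H]2Oc3c(OC)cc(C#N)cc3[C@H]2CO[Si](C(C)C)(C(C)C)C(C)C)cc1OC
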